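**Strategy**

Ring C is made last: the flavonol is reached by isomerising an aurone spiro-epoxide, so the route rests on forming O1–C2. The step exploits ring B, whose 4'-oxygen lies para to C1'; once freed by fluoride, this phenoxide opens the epoxide at the benzylic carbon (the future C2) as a quinone methide, the furanone unravels to an aryl 1,2-diketone, and the released ring A oxygen beside the 1,1-dimethylallyl group closes the six-membered ring while O5 stays capped. The precursor is the racemic epoxide of a Z-aurone bearing MOM ethers at O5 and O7 and triisopropylsilyl ethers on ring B, assembled from a ring A benzofuranone and a 2,3-diprenylbenzaldehyde.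

Key step: step 11

Remark: the target has no stereocentre, so the epoxide is carried as a racemate and either relative configuration would serve; 5-bromovanillin and tributyl(3-methylbut-2-enyl)stannane are taken as purchased.

Design note: ring B carries triisopropylsilyl rather than smaller silyl ethers. They must outlast the basic hydroperoxide of step 10, since unmasking there would release the quinone methide in the presence of peroxide.

**Route**

Step 1
Reactants: 1 2,4,6-trihydroxyacetophenone; 2 prenyl bromide (1-bromo-3-methylbut-2-ene)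
Product: 3 1-[2,6-dihydroxy-4-(3-methylbut-2-enyloxy)phenyl]ethanone
Conditions: K2CO3 (1.0 equiv), acetone, rt to 40 °C
Reagents that add atoms: none
Why: Williamson etherification with a weak base and one equivalent of halide should take the 4-hydroxyl, the most acidic one because it is not held in a hydrogen bond to the ketone.

Step 2
Reactants: 3 1-[2,6-dihydroxy-4-(3-methylbut-2-enyloxy)phenyl]ethanone
Product: 6 1-[2,4,6-trihydroxy-3-(2-methylbut-3-en-2-yl)phenyl]ethanone, via bis(trimethylsilyl) ether 4 (not isolated), via tris(trimethylsilyl) ether 5 (not isolated)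
Conditions: N,O-bis(trimethylsilyl)acetamide (4 equiv), N,N-diethylaniline, 190 °C, sealed tube, argon; then MeOH, K2CO3 (cat.), rt
Reagents that add atoms: none
Why: Aromatic Claisen rearrangement: the [3,3] shift with allyl inversion delivers the 2-methylbut-3-en-2-yl group to an ortho carbon, the two ortho positions being equivalent by symmetry and the para position blocked by the acetyl group, while silylation of the liberated phenol in the flask suppresses the abnormal Claisen and ring-closure pathways of o-(1,1-dimethylallyl)phenols and methanolysis then returns the free triol.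

Step 3
Reactants: 6 1-[2,4,6-trihydroxy-3-(2-methylbut-3-en-2-yl)phenyl]ethanone
Product: 7 1-[2-hydroxy-4,6-bis(methoxymethoxy)-3-(2-methylbut-3-en-2-yl)phenyl]ethanone
Conditions: MOMCl (2.2 equiv), i-Pr2NEt (3 equiv), CH2Cl2, 0 °C to rt
Reagents that add atoms: chloromethyl methyl ether, COCCl
Why: Base-mediated O-alkylation to the acetal (MOM protection) should take the 4-hydroxyl first, as the most acidic one, and then the 6-hydroxyl, because the 2-hydroxyl is wedged between the acetyl and the tertiary alkyl group and locked in the hydrogen bond to the ketone, which leaves exactly the phenol needed for furanone closure.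

Step 4
Reactants: 7 1-[2-hydroxy-4,6-bis(methoxymethoxy)-3-(2-methylbut-3-en-2-yl)phenyl]ethanone
Product: 10 4,6-bis(methoxymethoxy)-7-(2-methylbut-3-en-2-yl)benzofuran-3(2H)-one, via bis-silyl enol ether 8 (not isolated), via silylated bromoketone 9 (not isolated)
Conditions: LiN(SiMe3)2 (2.2 equiv), Me3SiCl (2.5 equiv), THF, −78 °C; NBS (1.05 equiv), −78 °C; then K2CO3, MeOH, 0 °C to rt
Reagents that add atoms: none
Why: Regiospecific α-bromination of the methyl ketone through its trimethylsilyl enol ether (the phenol is silylated at the same time, which keeps the electron-rich ring and the terminal alkene from competing for the bromine source at −78 °C), then methanolysis of the aryl silyl ether and intramolecular Williamson etherification (5-exo-tet) should close the benzofuran-3(2H)-one.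

Step 5
Reactants: 11 5-bromovanillin (3-bromo-4-hydroxy-5-methoxybenzaldehyde)
Product: 12 2,3-dibromo-4-hydroxy-5-methoxybenzaldehyde
Conditions: Br2 (1.1 equiv), Fe powder (cat.), NaOAc, AcOH, rt
Reagents that add atoms: bromine, BrBr
Why: Electrophilic aromatic bromination should go to the remaining position para to the methoxy group, next to the existing bromine, the established second site of halogenation for this phenol.

Step 6
Reactants: 12 2,3-dibromo-4-hydroxy-5-methoxybenzaldehyde
Product: 13 2,3-dibromo-4,5-dihydroxybenzaldehyde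
Conditions: AlCl3 (1.5 equiv), pyridine (4.5 equiv), CH2Cl2, reflux; then 2 M HCl
Reagents that add atoms: none
Why: Chelation-assisted O-demethylation of an o-hydroxyanisole: the aluminium phenoxide binds the neighbouring methoxy oxygen and pyridine takes the methyl group by SN2, which leaves the aldehyde and both bromines untouched.

Step 7
Reactants: 13 2,3-dibromo-4,5-dihydroxybenzaldehyde
Product: 14 2,3-dibromo-4,5-bis(triisopropylsilyloxy)benzaldehyde
Conditions: i-Pr3SiOTf (2.4 equiv), 2,6-lutidine (3 equiv), CH2Cl2, 0 °C to rt
Reagents that add atoms: triisopropylsilyl trifluoromethanesulfonate, CC(C)[Si](OS(=O)(=O)C(F)(F)F)(C(C)C)C(C)C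
Why: Silylation of both phenols with a silyl triflate and a hindered pyridine base, the triflate being reactive enough for the hydroxyl flanked by bromine and a silyloxy group.

Step 8
Reactants: 14 2,3-dibromo-4,5-bis(triisopropylsilyloxy)benzaldehyde; 15 tributyl(3-methylbut-2-enyl)stannane (2.6 equiv)
Product: 16 2,3-bis(3-methylbut-2-enyl)-4,5-bis(triisopropylsilyloxy)benzaldehyde
Conditions: Pd(PPh3)4 (10 mol %), DMF, 95 °C, argon; tin removed on K2CO3-doped silica
Reagents that add atoms: none
Why: Twofold Stille coupling: oxidative addition of each C–Br bond to zerovalent palladium, transfer of the allyl unit from tin and reductive elimination at the less substituted allyl terminus should give the linear 3-methylbut-2-enyl groups, and the absence of fluoride additives keeps the silyl ethers in place.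

Step 9
Reactants: 10 4,6-bis(methoxymethoxy)-7-(2-methylbut-3-en-2-yl)benzofuran-3(2H)-one; 16 2,3-bis(3-methylbut-2-enyl)-4,5-bis(triisopropylsilyloxy)benzaldehyde
Product: 17 (Z)-2-[2,3-bis(3-methylbut-2-enyl)-4,5-bis(triisopropylsilyloxy)benzylidene]-4,6-bis(methoxymethoxy)-7-(2-methylbut-3-en-2-yl)benzofuran-3(2H)-one
Conditions: neutral Al2O3 (activated), CH2Cl2, rt
Reagents that add atoms: none
Why: Aldol condensation (Knoevenagel type) of the acidic C2 methylene of the benzofuranone with the aldehyde on a neutral oxide surface that spares acetals and silyl ethers; dehydration under thermodynamic control should give the Z-alkene, with the aryl group on the side of the ring oxygen and away from the carbonyl.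

Step 10
Reactants: 17 the Z-aurone
Product: 18 (2S*,3'S*)-3'-[2,3-bis(3-methylbut-2-enyl)-4,5-bis(triisopropylsilyloxy)phenyl]-4,6-bis(methoxymethoxy)-7-(2-methylbut-3-en-2-yl)spiro[benzofuran-2(3H),2'-oxiran]-3-one (racemic, aryl cis to the ring oxygen)
Conditions: t-BuOOH (anhydrous, in decane, 3 equiv), DBU (1.5 equiv), toluene, 0 °C to rt; filtration through Et3N-deactivated silica
Reagents that add atoms: tert-butyl hydroperoxide, CC(C)(C)OO
Why: Weitz–Scheffer nucleophilic epoxidation: the tert-butyl peroxide anion adds to the benzylic carbon of the enone and the enolate closes on the O–O bond, so the three isolated, electron-rich alkenes are left alone; both new stereocentres (the spiro carbon and the benzylic carbon) form in this one event, their relative configuration following from the Z geometry if ring closure outruns bond rotation, and the product is racemic since nothing chiral is present.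

Step 11
Reactants: 18 the aurone spiro-epoxide
Product: 22 3-hydroxy-2-[4,5-dihydroxy-2,3-bis(3-methylbut-2-enyl)phenyl]-5,7-bis(methoxymethoxy)-8-(2-methylbut-3-en-2-yl)chromen-4-one, via catechol epoxide 19 (not isolated), via quinone methide diketone 20 (not isolated), via chroman-3,4-dione 21 (not isolated)
Conditions: Bu4NF (1.0 M in THF, 2.5 equiv), degassed THF, 0 °C to rt, argon; then AcOH
Reagents that add atoms: none
Why: Proposed new method: fluoride cleaves both aryl O–Si bonds to give the dianion of 19, whose 4'-phenoxide, para to C1', expels the epoxide oxygen from the benzylic carbon to form a para-quinone methide, while the alkoxide left on the spiro carbon, a hemiketal, collapses to the 1,2-diketone 20 and releases the ring A aryloxide; this aryloxide adds to the methide carbon (1,6-addition, forming O1–C2) to give chroman-3,4-dione 21, which enolises to the chromen-4-one. The closest known reaction type is the Auwers flavonol synthesis, in which the same o-hydroxyaryl 1,2-diketone closes on a benzylic bromide, combined with the base-induced formation of quinone methides from p-hydroxybenzyl derivatives; here a vinylogous electrophile takes the place of the bromide. Ring C (O1, C2, C3, C4, C4a, C8a) closes in a 6-exo-trig oxa-conjugate addition. The only stereocentre formed, C2 of 21, is transient and is erased by enolisation, as are both epoxide centres, so no control element is needed. Ring size is secured because reclosure of the aryloxide on the neighbouring carbonyl only regenerates a reversible five-membered hemiketal, whereas the 1,6-addition is followed by irreversible aromatisation to the pyranone. Regiochemistry (8- and not 6-substitution) is secured because O5 stays a MOM acetal, which leaves the oxygen beside the 1,1-dimethylallyl group as the sole ring A nucleophile, and the basic, non-oxidising medium leaves the three alkenes untouched.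

Step 12
Reactants: 22 the 5,7-bis(methoxymethyl) ether of the target
Product: 23 Broussoflavonol C
Conditions: HCl (1 M in MeOH), 40 °C, argon
Reagents that add atoms: none
Why: Acid-catalysed acetal exchange with methanol removes both MOM groups (the one at O5, peri to the carbonyl, first), and dilute acid at mild temperature is chosen so that the phenols flanking the prenyl and 1,1-dimethylallyl groups do not add to their alkenes.

**Compound list**

1 | 2,4,6-trihydroxyacetophenone | CC(=O)c1c(O)cc(O)cc1O | starting material
2 | prenyl bromide (1-bromo-3-methylbut-2-ene) | CC(C)=CCBr | starting material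
3 | 1-[2,6-dihydroxy-4-(3-methylbut-2-enyloxy)phenyl]ethanone | CC(=O)c1c(O)cc(OCC=C(C)C)cc1O | intermediate
4 | 1-[4-(3-methylbut-2-enyloxy)-2,6-bis(trimethylsilyloxy)phenyl]ethanone (not isolated) | CC(=O)c1c(O[Si](C)(C)C)cc(OCC=C(C)C)cc1O[Si](C)(C)C | intermediate
5 | 1-[3-(2-methylbut-3-en-2-yl)-2,4,6-tris(trimethylsilyloxy)phenyl]ethanone (not isolated) | CC(=O)c1c(O[Si](C)(C)C)cc(O[Si](C)(C)C)c(C(C)(C)C=C)c1O[Si](C)(C)C | intermediate
6 | 1-[2,4,6-trihydroxy-3-(2-methylbut-3-en-2-yl)phenyl]ethanone | CC(=O)c1c(O)cc(O)c(C(C)(C)C=C)c1O | intermediate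
7 | 1-[2-hydroxy-4,6-bis(methoxymethoxy)-3-(2-methylbut-3-en-2-yl)phenyl]ethanone | CC(=O)c1c(OCOC)cc(OCOC)c(C(C)(C)C=C)c1O | intermediate
8 | trimethylsilyl enol ether of 7 with the phenol also silylated (not isolated) | C=C(O[Si](C)(C)C)c1c(OCOC)cc(OCOC)c(C(C)(C)C=C)c1O[Si](C)(C)C | intermediate
9 | 2-bromo-1-[4,6-bis(methoxymethoxy)-3-(2-methylbut-3-en-2-yl)-2-(trimethylsilyloxy)phenyl]ethanone (not isolated) | O=C(CBr)c1c(OCOC)cc(OCOC)c(C(C)(C)C=C)c1O[Si](C)(C)C | intermediate
10 | 4,6-bis(methoxymethoxy)-7-(2-methylbut-3-en-2-yl)benzofuran-3(2H)-one | O=C1COc2c(C(C)(C)C=C)c(OCOC)cc(OCOC)c12 | intermediate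
11 | 5-bromovanillin (3-bromo-4-hydroxy-5-methoxybenzaldehyde) | COc1cc(C=O)cc(Br)c1O | starting material
12 | 2,3-dibromo-4-hydroxy-5-methoxybenzaldehyde | COc1cc(C=O)c(Br)c(Br)c1O | intermediate
13 | 2,3-dibromo-4,5-dihydroxybenzaldehyde | O=Cc1cc(O)c(O)c(Br)c1Br | intermediate
14 | 2,3-dibromo-4,5-bis(triisopropylsilyloxy)benzaldehyde | O=Cc1cc(O[Si](C(C)C)(C(C)C)C(C)C)c(O[Si](C(C)C)(C(C)C)C(C)C)c(Br)c1Br | intermediate
15 | tributyl(3-methylbut-2-enyl)stannane | CCCC[Sn](CCCC)(CCCC)CC=C(C)C | starting material
16 | 2,3-bis(3-methylbut-2-enyl)-4,5-bis(triisopropylsilyloxy)benzaldehyde | O=Cc1cc(O[Si](C(C)C)(C(C)C)C(C)C)c(O[Si](C(C)C)(C(C)C)C(C)C)c(CC=C(C)C)c1CC=C(C)C | intermediate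
17 | (Z)-2-[2,3-bis(3-methylbut-2-enyl)-4,5-bis(triisopropylsilyloxy)benzylidene]-4,6-bis(methoxymethoxy)-7-(2-methylbut-3-en-2-yl)benzofuran-3(2H)-one | O=C1c2c(OCOC)cc(OCOC)c(C(C)(C)C=C)c2O/C1=C\c1cc(O[Si](C(C)C)(C(C)C)C(C)C)c(O[Si](C(C)C)(C(C)C)C(C)C)c(CC=C(C)C)c1CC=C(C)C | intermediate
18 | (2S*,3'S*)-3'-[2,3-bis(3-methylbut-2-enyl)-4,5-bis(triisopropylsilyloxy)phenyl]-4,6-bis(methoxymethoxy)-7-(2-methylbut-3-en-2-yl)spiro[benzofuran-2(3H),2'-oxiran]-3-one, racemic, aryl cis to the ring oxygen | O=C1c2c(OCOC)cc(OCOC)c(C(C)(C)C=C)c2O[C@]13O[C@H]3c1cc(O[Si](C(C)C)(C(C)C)C(C)C)c(O[Si](C(C)C)(C(C)C)C(C)C)c(CC=C(C)C)c1CC=C(C)C | intermediate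
19 | (2S*,3'S*)-3'-[4,5-dihydroxy-2,3-bis(3-methylbut-2-enyl)phenyl]-4,6-bis(methoxymethoxy)-7-(2-methylbut-3-en-2-yl)spiro[benzofuran-2(3H),2'-oxiran]-3-one, racemic (not isolated) | O=C1c2c(OCOC)cc(OCOC)c(C(C)(C)C=C)c2O[C@]13O[C@H]3c1cc(O)c(O)c(CC=C(C)C)c1CC=C(C)C | intermediate
20 | 1-[2-hydroxy-4,6-bis(methoxymethoxy)-3-(2-methylbut-3-en-2-yl)phenyl]-3-[5-hydroxy-2,3-bis(3-methylbut-2-enyl)-4-oxocyclohexa-2,5-dien-1-ylidene]propane-1,2-dione (not isolated) | C=CC(C)(C)c1c(O)c(C(=O)C(=O)C=C2C=C(O)C(=O)C(CC=C(C)C)=C2CC=C(C)C)c(OCOC)cc1OCOC | intermediate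
21 | 2-[4,5-dihydroxy-2,3-bis(3-methylbut-2-enyl)phenyl]-5,7-bis(methoxymethoxy)-8-(2-methylbut-3-en-2-yl)chromane-3,4-dione, racemic (not isolated) | C=CC(C)(C)c1c(OCOC)cc(OCOC)c2c1OC(c1cc(O)c(O)c(CC=C(C)C)c1CC=C(C)C)C(=O)C2=O | intermediate
22 | 3-hydroxy-2-[4,5-dihydroxy-2,3-bis(3-methylbut-2-enyl)phenyl]-5,7-bis(methoxymethoxy)-8-(2-methylbut-3-en-2-yl)chromen-4-one | C=CC(C)(C)c1c(OCOC)cc(OCOC)c2c(=O)c(O)c(-c3cc(O)c(O)c(CC=C(C)C)c3CC=C(C)C)oc12 | intermediate
23 | Broussoflavonol C, 3,5,7-trihydroxy-2-[4,5-dihydroxy-2,3-bis(3-methylbut-2-enyl)phenyl]-8-(2-methylbut-3-en-2-yl)chromen-4-one | C=CC(C)(C)c1c(O)cc(O)c2c(=O)c(O)c(-c3cc(O)c(O)c(CC=C(C)C)c3CC=C(C)C)oc12 | target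

**Step count and risks**

Total step count: 12. Longest linear sequence: 8 steps (steps 1–4 then 9–12; the ring B branch, steps 5–8 then 9–12, is equally long).

Steps most likely to fail:

1. Step 11. The quinone methide may be intercepted by fluoride, hydroxide or water before the ring A aryloxide reaches the methide carbon, the aryloxide may settle back into five-membered hemiketal products, or the polyanionic catechol may be oxidised by traces of air. Fallback with known chemistry, setting out from 18: the epoxide is opened at the benzylic carbon with LiCl and AcOH in THF to give the chlorohydrin hemiketal F1. F1 is then treated with KOH in degassed EtOH, the base-induced ring-expansion stage of the Auwers flavonol synthesis with chloride in place of bromide: the hemiketal opens to the diketone aryloxide, which displaces the benzylic chloride, and the hydroxide also removes the silyl ethers. The sequence comes back to the route at 22.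

2. Step 10. Conjugate addition of the peroxide anion to this push–pull, electron-rich enone may be slow, giving the anion time to attack silicon (premature unmasking in the presence of peroxide) or the ketone. Fallback, setting out from 10 and bypassing 17: chlorination of the lithium enolate (LiN(SiMe3)2, THF, −78 °C, then N-chlorosuccinimide) gives the 2-chloro ketone F2. A Darzens condensation of F2 with 16 (LiN(SiMe3)2, THF, −78 to 0 °C), in which the aldolate displaces chloride to close the oxirane, should then give 18, possibly together with its epimer F3, which is equally competent in step 11. The sequence comes back to the route at 18.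

3. Step 9. Self-condensation of the benzofuranone may outrun the cross-condensation with a hindered, electron-rich aldehyde, or the aldol equilibrium may lie on the side of the components. Fallback, setting out from 10: a directed aldol addition of the preformed lithium enolate (LiN(SiMe3)2, THF, −78 °C) to 16 gives the β-hydroxy ketone F4. Treatment with MsCl and Et3N in CH2Cl2 (0 °C to rt) forms its methanesulfonate F5, which eliminates in the flask (E1cB) to the thermodynamic Z-alkene. The sequence comes back to the route at 17.

Further compounds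
F1 | step 11 | 2-{chloro[2,3-bis(3-methylbut-2-enyl)-4,5-bis(triisopropylsilyloxy)phenyl]methyl}-2-hydroxy-4,6-bis(methoxymethoxy)-7-(2-methylbut-3-en-2-yl)benzofuran-3(2H)-one, racemic, mixture of diastereomers | O=C1c2c(OCOC)cc(OCOC)c(C(C)(C)C=C)c2OC1(O)C(Cl)c1cc(O[Si](C(C)C)(C(C)C)C(C)C)c(O[Si](C(C)C)(C(C)C)C(C)C)c(CC=C(C)C)c1CC=C(C)C
F2 | step 10 | 2-chloro-4,6-bis(methoxymethoxy)-7-(2-methylbut-3-en-2-yl)benzofuran-3(2H)-one, racemic | O=C1C(Cl)Oc2c(C(C)(C)C=C)c(OCOC)cc(OCOC)c12
F3 | step 10 | (2S*,3'R*)-epimer of 18, racemic, aryl trans to the ring oxygen | O=C1c2c(OCOC)cc(OCOC)c(C(C)(C)C=C)c2O[C@]13O[C@@H]3c1cc(O[Si](C(C)C)(C(C)C)C(C)C)c(O[Si](C(C)C)(C(C)C)C(C)C)c(CC=C(C)C)c1CC=C(C)C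
F4 | step 9 | 2-{hydroxy[2,3-bis(3-methylbut-2-enyl)-4,5-bis(triisopropylsilyloxy)phenyl]methyl}-4,6-bis(methoxymethoxy)-7-(2-methylbut-3-en-2-yl)benzofuran-3(2H)-one, racemic, mixture of diastereomers | O=C1C(C(O)c3cc(O[Si](C(C)C)(C(C)C)C(C)C)c(O[Si](C(C)C)(C(C)C)C(C)C)c(CC=C(C)C)c3CC=C(C)C)Oc2c(C(C)(C)C=C)c(OCOC)cc(OCOC)c12
F5 | step 9 | methanesulfonate of F4, racemic, mixture of diastereomers | O=C1C(C(OS(C)(=O)=O)c3cc(O[Si](C(C)C)(C(C)C)C(C)C)c(O[Si](C(C)C)(C(C)C)C(C)C)c(CC=C(C)C)c3CC=C(C)C)Oc2c(C(C)(C)C=C)c(OCOC)cc(OCOC)c12
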